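**Retrosynthetic overview**
1. Last bonds made: the C19–O ester bond (acylation of ent-labda-8(17),13(16),14-trien-19-ol with phenol-protected p-coumaric acid) and the C13–C14 bond of the diene (enol triflate of a C13 methyl ketone plus a vinylstannane).
2. The decalin comes in one operation from an acyclic (E,E)-diene 2-methyl-β-keto ester by oxidative radical bicyclisation: C4–C5 closes ring A first, C9–C10 closes ring B last, and the C8 radical ends as the 8(17)-methylene.
3. Enabling feature: the quaternary C4 of ring A carries a methyl group and an oxidised carbon (C19) and lies next to C3, while C5, C10, C9 and the exocyclic C8=C17 of ring B map onto the two trisubstituted alkenes of a geranyl unit. A temporary C3 ketone therefore makes C4 a 1,3-dicarbonyl radical, and a chiral 8-phenylmenthyl ester at C19 fixes the absolute configuration.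
4. Precursor: (E)-geranylacetone (side-chain ketone as dioxolane) is oxidised at its terminal E-methyl group, brominated, and used to alkylate the dianion of 8-phenylmenthyl 2-methylacetoacetate.
5. After the cyclisation the C3 ketone is removed through its tosylhydrazone, and LiAlH4 cleaves the auxiliary while giving the C19 alcohol.

Key step: step 6

Remark: the sense of induction in step 6 is assigned with the usual shielding model for 8-phenylmenthyl esters (ester carbonyl syn to the carbinol hydrogen and anti to the ring ketone, aryl group covering one face of the planar radical), which calls for the (1S,2R,5S)-auxiliary to reach the ent series; if the sense proved to be the reverse, the enantiomeric auxiliary would be used with no other change.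

**Route**

Step 1
Reactants: 1 (1S,2R,5S)-(+)-8-phenylmenthol; 2 ethyl 2-methylacetoacetate
Product: 3 (1S,2R,5S)-8-phenylmenthyl 2-methyl-3-oxobutanoate (both C2 epimers)
Conditions: DMAP (0.3 equiv), toluene, reflux, 4 Å molecular sieves (EtOH removed)
Reagents that add atoms: none
Why: DMAP-catalysed transesterification of a β-keto ester, which runs through the acylketene and so tolerates the hindered secondary alcohol; the carbinol stereocentres are untouched and the α-centre is of no consequence because it becomes the radical carbon.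

Step 2
Reactants: 4 (E)-geranylacetone
Product: 5 2-[(3E)-4,8-dimethylnona-3,7-dien-1-yl]-2-methyl-1,3-dioxolane
Conditions: HOCH2CH2OH (3 equiv), PPTS (0.05 equiv), benzene, reflux, Dean–Stark trap
Reagents that add atoms: ethylene glycol, OCCO
Why: acid-catalysed ketalisation with azeotropic removal of water, mild enough to leave both trisubstituted alkenes and the E geometry unchanged; no stereocentre is formed.

Step 3
Reactants: 5 2-[(3E)-4,8-dimethylnona-3,7-dien-1-yl]-2-methyl-1,3-dioxolane
Product: 6 (2E,6E)-2,6-dimethyl-9-(2-methyl-1,3-dioxolan-2-yl)nona-2,6-dien-1-ol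
Conditions: SeO2 (0.2 equiv), t-BuOOH (3 equiv), salicylic acid (0.1 equiv), CH2Cl2, 0 °C to rt
Reagents that add atoms: selenium dioxide, O=[Se]=O (oxygen donor, turned over by tert-butyl hydroperoxide, CC(C)(C)OO)
Why: SeO2-catalysed allylic oxidation (Riley oxidation: ene reaction then [2,3]-sigmatropic shift), which is selective for the E-methyl group of the terminal, most electron-rich and least hindered trisubstituted alkene and gives the (E)-allylic alcohol.

Step 4
Reactants: 6 (2E,6E)-2,6-dimethyl-9-(2-methyl-1,3-dioxolan-2-yl)nona-2,6-dien-1-ol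
Product: 7 2-[(3E,7E)-9-bromo-4,8-dimethylnona-3,7-dien-1-yl]-2-methyl-1,3-dioxolane
Conditions: CBr4 (1.2 equiv), PPh3 (1.2 equiv), CH2Cl2, −20 to 0 °C
Reagents that add atoms: carbon tetrabromide, BrC(Br)(Br)Br
Why: Appel reaction under neutral conditions, an SN2 displacement at the primary carbon that keeps the dioxolane and the alkene geometry.

Step 5
Reactants: 3 (1S,2R,5S)-8-phenylmenthyl 2-methyl-3-oxobutanoate; 7 2-[(3E,7E)-9-bromo-4,8-dimethylnona-3,7-dien-1-yl]-2-methyl-1,3-dioxolane
Product: 8 (1S,2R,5S)-8-phenylmenthyl (6E,10E)-2,6,10-trimethyl-13-(2-methyl-1,3-dioxolan-2-yl)-3-oxotrideca-6,10-dienoate (both C2 epimers)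
Conditions: 3, LiN(iPr)2 (2.2 equiv), THF, −78 to 0 °C; then 7, −78 to 0 °C; aq. NH4Cl
Reagents that add atoms: none
Why: γ-alkylation of a β-keto ester dianion, in which the more basic terminal carbanion is alkylated selectively by the allylic bromide (SN2, geometry retained); no stereocentre of consequence is formed.

Step 6
Reactants: 8 (1S,2R,5S)-8-phenylmenthyl (6E,10E)-2,6,10-trimethyl-13-(2-methyl-1,3-dioxolan-2-yl)-3-oxotrideca-6,10-dienoate
Product: 9 (1S,2R,5S)-8-phenylmenthyl ent-13,13-(ethylenedioxy)-3-oxo-14,15-dinorlabd-8(17)-en-19-oate [(4S,5S,9R,10S); trans-decalin, ester axial at C4 and cis to the C10 methyl, C9 side chain equatorial]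
Conditions: Mn(OAc)3·2H2O (2.2 equiv), Cu(OAc)2·H2O (1 equiv), KOAc (2 equiv), degassed AcOH, 25–40 °C
Reagents that add atoms: none
Why: Trivalent manganese oxidises the enol form of the 2-methyl-β-keto ester to a tertiary 1,3-dicarbonyl radical at C4, which adds to C5 of the (E)-C5=C10 alkene in a 6-endo-trig closure (ring A) to give a tertiary C10 radical; this adds to C9 of the (E)-C8=C9 alkene in a second 6-endo-trig closure (ring B), and the tertiary C8 radical is captured by divalent copper and loses a C17 hydrogen by oxidative β-hydride elimination to give the exocyclic 8(17)-methylene. The closest known reaction type is the Mn(OAc)3/Cu(OAc)2 oxidative free-radical polyene cyclisation of 2-alkyl acetoacetate esters, including its 8-phenylmenthyl ester version for trans-fused decalins with an axial C4 carboxyl group. C4 is set by the chair transition state of ring A, in which the C3 carbonyl lies in the forming ring and the ester takes the axial position, and its absolute sense by the aryl group of the auxiliary, which covers one face of the planar radical so that C5 bonds to the open face. C5 and C10 follow from the E geometry of the C5=C10 alkene in a chair–chair array (H-5 and the C10 methyl trans, trans ring fusion), and C9 from the E geometry of the C8=C9 alkene in the chair of ring B, which places the side chain equatorial and cis to the C10 methyl. The step needs 6-endo regioselectivity (secured by the trisubstituted alkenes, each attacked at its less substituted carbon to give a tertiary radical), Hofmann-type termination (copper removes the least hindered methyl hydrogen) and chemoselectivity (only the 1,3-dicarbonyl unit is oxidised at this temperature, the product has no hydrogen left at C4, and the ketal side chain offers no further alkene to the C8 radical).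

Step 7
Reactants: 9 (1S,2R,5S)-8-phenylmenthyl ent-13,13-(ethylenedioxy)-3-oxo-14,15-dinorlabd-8(17)-en-19-oate
Product: 10 C3 p-toluenesulfonylhydrazone of 9
Conditions: TsNHNH2 (3 equiv), EtOH, 4 Å molecular sieves, 70 °C
Reagents that add atoms: p-toluenesulfonyl hydrazide, Cc1ccc(cc1)S(=O)(=O)NN
Why: hydrazone condensation at the only free carbonyl group (C3), run without added acid so that the dioxolane and the exocyclic alkene persist; no stereocentre changes.

Step 8
Reactants: 10 C3 p-toluenesulfonylhydrazone of 9
Product: 12 (1S,2R,5S)-8-phenylmenthyl ent-13-oxo-14,15-dinorlabd-8(17)-en-19-oate, via C3-methylene dioxolane 11 (not isolated)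
Conditions: catecholborane (2 equiv), CHCl3, 0 °C to rt; NaOAc·3H2O, reflux; then PPTS, acetone/H2O (4:1), 50 °C
Reagents that add atoms: water, O
Why: Caglioti-type reductive deoxygenation of the tosylhydrazone (hydroboration of C=N, then acetate-induced loss of sulfinate and N2 from the diazene) should turn C3 into CH2 without touching the quaternary C4 centre, the ester or the 8(17)-alkene, and the mild acetal hydrolysis then frees the methyl ketone.

Step 9
Reactants: 12 (1S,2R,5S)-8-phenylmenthyl ent-13-oxo-14,15-dinorlabd-8(17)-en-19-oate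
Product: 13 (1S,2R,5S)-8-phenylmenthyl ent-13-(trifluoromethylsulfonyloxy)-14,15-dinorlabda-8(17),13(16)-dien-19-oate
Conditions: KN(SiMe3)2 (1.1 equiv), THF, −78 °C; PhNTf2 (1.2 equiv), −78 to 0 °C
Reagents that add atoms: N-phenylbis(trifluoromethanesulfonimide), O=S(=O)(N(c1ccccc1)S(=O)(=O)C(F)(F)F)C(F)(F)F
Why: kinetic enolisation of a methyl ketone at the methyl group with a bulky amide base and O-sulfonylation of the enolate (enol triflate formation); the auxiliary ester has no α-hydrogen and is shielded, so it should not be touched.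

Step 10
Reactants: 13 (1S,2R,5S)-8-phenylmenthyl ent-13-(trifluoromethylsulfonyloxy)-14,15-dinorlabda-8(17),13(16)-dien-19-oate
Product: 14 (1S,2R,5S)-8-phenylmenthyl ent-labda-8(17),13(16),14-trien-19-oate
Conditions: Bu3SnCH=CH2 (1.3 equiv), Pd(PPh3)4 (0.05 equiv), LiCl (3 equiv), THF, 65 °C
Reagents that add atoms: tributyl(vinyl)stannane, C=C[Sn](CCCC)(CCCC)CCCC
Why: Stille coupling of an enol triflate with a vinylstannane at zerovalent palladium, the standard entry to 2-substituted 1,3-butadienes; the 1,1-disubstituted 8(17)-alkene does not take part.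

Step 11
Reactants: 14 (1S,2R,5S)-8-phenylmenthyl ent-labda-8(17),13(16),14-trien-19-oate
Product: 15 ent-labda-8(17),13(16),14-trien-19-ol, [(1R,4aS,5R,8aS)-1,4a-dimethyl-6-methylidene-5-(3-methylidenepent-4-en-1-yl)decahydronaphthalen-1-yl]methanol
Conditions: LiAlH4 (3 equiv), THF, 0 °C to reflux; aq. NaOH work-up
Reagents that add atoms: none
Why: hydride reduction of the ester to the primary alcohol with release of the auxiliary alcohol 1 for re-use; C4 carries no hydrogen and cannot epimerise, and unactivated alkenes and the diene are inert to LiAlH4.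

Step 12
Reactants: 15 ent-labda-8(17),13(16),14-trien-19-ol; 16 (E)-4-acetoxycinnamic acid
Product: 18 ent-labda-8(17),13(16),14-trien-19-yl (E)-4-acetoxycinnamate, via acid chloride 17 (not isolated)
Conditions: 16, (COCl)2 (1.2 equiv), DMF (cat.), CH2Cl2, rt, then evaporation; 15, pyridine, DMAP (0.1 equiv), CH2Cl2, 0 °C to rt
Reagents that add atoms: none
Why: acylation of the neopentyl-type primary alcohol by an acid chloride under nucleophilic catalysis (Einhorn-type acylation), with the phenol masked as its acetate so that it cannot compete; the E geometry of the cinnamoyl unit is retained.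

Step 13
Reactants: 18 ent-labda-8(17),13(16),14-trien-19-yl (E)-4-acetoxycinnamate
Product: 19 CNP0131099.1, ent-labda-8(17),13(16),14-trien-19-yl (E)-4-hydroxycinnamate
Conditions: pyrrolidine (1.5 equiv), CH2Cl2, 0 °C; aq. NH4Cl work-up
Reagents that add atoms: none
Why: chemoselective aminolysis of the aryl acetate, which is far more electrophilic than the hindered, conjugated alkyl cinnamate, so that only the phenol should be released.

**Compound list**

1 | (1S,2R,5S)-(+)-8-phenylmenthol, (1S,2R,5S)-5-methyl-2-(2-phenylpropan-2-yl)cyclohexan-1-ol | O[C@H]1C[C@@H](C)CC[C@@H]1C(C)(C)c1ccccc1 | starting material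
2 | ethyl 2-methylacetoacetate | CCOC(=O)C(C)C(C)=O | starting material
3 | (1S,2R,5S)-8-phenylmenthyl 2-methyl-3-oxobutanoate | CC(=O)C(C)C(=O)O[C@H]1C[C@@H](C)CC[C@@H]1C(C)(C)c1ccccc1 | intermediate
4 | (E)-geranylacetone, (5E)-6,10-dimethylundeca-5,9-dien-2-one | CC(C)=CCC/C(C)=C/CCC(C)=O | starting material
5 | 2-[(3E)-4,8-dimethylnona-3,7-dien-1-yl]-2-methyl-1,3-dioxolane | CC(C)=CCC/C(C)=C/CCC1(C)OCCO1 | intermediate
6 | (2E,6E)-2,6-dimethyl-9-(2-methyl-1,3-dioxolan-2-yl)nona-2,6-dien-1-ol | OC/C(C)=C/CC/C(C)=C/CCC1(C)OCCO1 | intermediate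
7 | 2-[(3E,7E)-9-bromo-4,8-dimethylnona-3,7-dien-1-yl]-2-methyl-1,3-dioxolane | BrC/C(C)=C/CC/C(C)=C/CCC1(C)OCCO1 | intermediate
8 | (1S,2R,5S)-8-phenylmenthyl (6E,10E)-2,6,10-trimethyl-13-(2-methyl-1,3-dioxolan-2-yl)-3-oxotrideca-6,10-dienoate | CC(C(=O)O[C@H]1C[C@@H](C)CC[C@@H]1C(C)(C)c1ccccc1)C(=O)CC/C(C)=C/CC/C(C)=C/CCC1(C)OCCO1 | intermediate
9 | (1S,2R,5S)-8-phenylmenthyl ent-13,13-(ethylenedioxy)-3-oxo-14,15-dinorlabd-8(17)-en-19-oate (4S,5S,9R,10S) | CC1(OCCO1)CC[C@@H]1C(=C)CC[C@@H]2[C@](C)(C(=O)O[C@H]3C[C@@H](C)CC[C@@H]3C(C)(C)c3ccccc3)C(=O)CC[C@@]12C | intermediate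
10 | C3 p-toluenesulfonylhydrazone of 9 | CC1(OCCO1)CC[C@@H]1C(=C)CC[C@@H]2[C@](C)(C(=O)O[C@H]3C[C@@H](C)CC[C@@H]3C(C)(C)c3ccccc3)C(=NNS(=O)(=O)c3ccc(C)cc3)CC[C@@]12C | intermediate
11 | (1S,2R,5S)-8-phenylmenthyl ent-13,13-(ethylenedioxy)-14,15-dinorlabd-8(17)-en-19-oate (4R,5S,9R,10S) | CC1(OCCO1)CC[C@@H]1C(=C)CC[C@@H]2[C@](C)(C(=O)O[C@H]3C[C@@H](C)CC[C@@H]3C(C)(C)c3ccccc3)CCC[C@@]12C | intermediate
12 | (1S,2R,5S)-8-phenylmenthyl ent-13-oxo-14,15-dinorlabd-8(17)-en-19-oate | CC(=O)CC[C@@H]1C(=C)CC[C@@H]2[C@](C)(C(=O)O[C@H]3C[C@@H](C)CC[C@@H]3C(C)(C)c3ccccc3)CCC[C@@]12C | intermediate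
13 | (1S,2R,5S)-8-phenylmenthyl ent-13-(trifluoromethylsulfonyloxy)-14,15-dinorlabda-8(17),13(16)-dien-19-oate | C=C(OS(=O)(=O)C(F)(F)F)CC[C@@H]1C(=C)CC[C@@H]2[C@](C)(C(=O)O[C@H]3C[C@@H](C)CC[C@@H]3C(C)(C)c3ccccc3)CCC[C@@]12C | intermediate
14 | (1S,2R,5S)-8-phenylmenthyl ent-labda-8(17),13(16),14-trien-19-oate | C=CC(=C)CC[C@@H]1C(=C)CC[C@@H]2[C@](C)(C(=O)O[C@H]3C[C@@H](C)CC[C@@H]3C(C)(C)c3ccccc3)CCC[C@@]12C | intermediate
15 | ent-labda-8(17),13(16),14-trien-19-ol (1R,4aS,5R,8aS in naphthalene numbering) | C=CC(=C)CC[C@@H]1C(=C)CC[C@@H]2[C@](C)(CO)CCC[C@@]12C | intermediate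
16 | (E)-4-acetoxycinnamic acid | CC(=O)Oc1ccc(/C=C/C(=O)O)cc1 | starting material
17 | (E)-4-acetoxycinnamoyl chloride | CC(=O)Oc1ccc(/C=C/C(Cl)=O)cc1 | intermediate
18 | ent-labda-8(17),13(16),14-trien-19-yl (E)-4-acetoxycinnamate | C=CC(=C)CC[C@@H]1C(=C)CC[C@@H]2[C@](C)(COC(=O)/C=C/c3ccc(OC(C)=O)cc3)CCC[C@@]12C | intermediate
19 | CNP0131099.1, ent-labda-8(17),13(16),14-trien-19-yl (E)-4-hydroxycinnamate (4R,5S,9R,10S) | C=CC(=C)CC[C@@H]1C(=C)CC[C@@H]2[C@](C)(COC(=O)/C=C/c3ccc(O)cc3)CCC[C@@]12C | target

**Step count**
Total: 13 steps. Longest linear sequence: 12 steps (4 to 19, steps 2–13); step 1 is the one-step side branch that joins at step 5.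

**Steps most likely to fail, with fallbacks**

Step 6. Enolisation of the 2-methyl-β-keto ester is slow, so the dioxolane is exposed to acetic acid for a long time and may be hydrolysed in part; this would give a mixture and blur the later distinction between the two carbonyl groups. A facial bias lower than expected would cost material only, since the minor isomers are diastereomers of 9 and should be removable at this stage. The fallback sets out from 8 and cyclises without the protecting group. The dioxolane is removed on purpose (PPTS, acetone/H2O, 50 °C) to give the acyclic diketo ester F1. F1 is cyclised under the conditions of step 6, a simple methyl ketone not being oxidised by Mn(OAc)3 at this temperature, to the bicyclic diketone F2. The unhindered side-chain ketone of F2 is then ketalised selectively with Me3SiOCH2CH2OSiMe3 and catalytic Me3SiOTf in CH2Cl2 at −78 °C, the C3 ketone being shielded by the quaternary C4 and the auxiliary ester. This comes back to the route at 9.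

Step 7. Condensation at the C3 carbonyl, flanked by the quaternary C4 and the bulky ester, may stall, and forcing it with acid would start exchange at the dioxolane. The fallback sets out from 9 and removes the oxygen by a radical route. NaBH4 (MeOH/THF, 0 °C) reduces the ketone to the C3 alcohol F3 (either epimer serves). 1,1'-Thiocarbonyldiimidazole with DMAP in 1,2-dichloroethane at 70 °C gives the imidazolyl thionocarbonate F4. Barton–McCombie deoxygenation (Bu3SnH, AIBN, toluene, 110 °C) then gives 11, which is isolated in this case and carried on by the hydrolysis stage of step 8 to 12.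

Step 12. Acyl transfer to the axial, neopentyl-type C19 hydroxyl is slow, so acetyl transfer from the aryl acetate or decay of the acid chloride may compete. The fallback sets out from 15 and builds the cinnamate on the alcohol instead of attaching it. Heating 15 with Meldrum's acid (toluene, 100 °C) gives the hydrogen malonate F5 by way of the acylketene. Knoevenagel–Doebner condensation of F5 with 4-hydroxybenzaldehyde (pyridine, piperidine cat., 60 °C) then forms the (E)-4-hydroxycinnamate with loss of CO2. This comes back to the route directly at 19 without phenol protection, so step 13 is not needed.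

**Further compounds**

F1 | step 6 | (1S,2R,5S)-8-phenylmenthyl (6E,10E)-2,6,10-trimethyl-3,14-dioxopentadeca-6,10-dienoate | CC(C(=O)O[C@H]1C[C@@H](C)CC[C@@H]1C(C)(C)c1ccccc1)C(=O)CC/C(C)=C/CC/C(C)=C/CCC(C)=O
F2 | step 6 | (1S,2R,5S)-8-phenylmenthyl ent-3,13-dioxo-14,15-dinorlabd-8(17)-en-19-oate | CC(=O)CC[C@@H]1C(=C)CC[C@@H]2[C@](C)(C(=O)O[C@H]3C[C@@H](C)CC[C@@H]3C(C)(C)c3ccccc3)C(=O)CC[C@@]12C
F3 | step 7 | (1S,2R,5S)-8-phenylmenthyl ent-13,13-(ethylenedioxy)-3-hydroxy-14,15-dinorlabd-8(17)-en-19-oate (C3 epimers) | CC1(OCCO1)CC[C@@H]1C(=C)CC[C@@H]2[C@](C)(C(=O)O[C@H]3C[C@@H](C)CC[C@@H]3C(C)(C)c3ccccc3)C(O)CC[C@@]12C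
F4 | step 7 | O-(C3) 1H-imidazole-1-carbothioate of F3 | CC1(OCCO1)CC[C@@H]1C(=C)CC[C@@H]2[C@](C)(C(=O)O[C@H]3C[C@@H](C)CC[C@@H]3C(C)(C)c3ccccc3)C(OC(=S)n3ccnc3)CC[C@@]12C
F5 | step 12 | ent-labda-8(17),13(16),14-trien-19-yl hydrogen malonate | C=CC(=C)CC[C@@H]1C(=C)CC[C@@H]2[C@](C)(COC(=O)CC(=O)O)CCC[C@@]12C
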